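**Retrosynthetic overview**
- The γ-lactone and the 23-membered carbocycle are formed last and together: an intramolecular aldol (C2 to C24) contracts a 24-membered 3-oxo macrolactone that carries a C2 butanoyloxy group and a C24 aldehyde, and the butanoyl group then shifts from O2 to O24. Ketone reduction, C3 acylation and desilylation finish the synthesis.
- The macrolactone (C1–O–C23) comes from acylketene lactonisation of a seco tert-butyl β-keto ester. Its Z,Z-diene comes from a 1,3-diyne made by alkyne–bromoalkyne coupling of a west (C1–C13) and an east (C14–C24) fragment.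
- West: the tetrahydropyran closes by oxa-Michael addition of O9 to C5 of an enone; C11 comes from conjugate alkynylation, C7 from a boron aldol, C9 from 1,3-anti reduction.
- East: the tetrahydrofuran closes by 5-exo attack of the C17 hydroxyl on C20 with inversion (chlorohydrin as epoxide surrogate). The chain comes from (R)-citronellal; C17 and C20 from organocatalytic chlorination, C21 from an aldol, C23 from CBS reduction.
- Ring order: tetrahydropyran and tetrahydrofuran (in separate fragments), then the 24-membered macrolactone, then the γ-lactone/carbocycle.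

Assumption: atoms are numbered C1–C24 along the polyketide chain (C1 lactone carbonyl, C2 tertiary carbinol, C24 lactone CH–O), and the antipodes named for the chiral catalysts and for Ipc2BCl are those expected from their usual models and would be exchanged for their enantiomers if a sense proved opposite.

**Route**

Step 1
Reactants: 1 tert-butyl 4-chloro-3-oxobutanoate
Product: 3 tert-butyl 3-oxo-4-(triphenyl-λ5-phosphanylidene)butanoate, via phosphonium chloride 2 (not isolated)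
Conditions: PPh3, THF, 50 °C; then Na2CO3 (aq), CH2Cl2, rt
Reagents that add atoms: triphenylphosphine, c1ccc(cc1)P(c1ccccc1)c1ccccc1
Why: SN2 displacement of the α-chloro ketone by the phosphine and deprotonation of the salt give the keto-stabilised ylide (standard Wittig reagent synthesis).

Step 2
Reactants: 4 (3E)-pent-3-en-2-one; 5 ethynyltri(propan-2-yl)silane
Product: 6 (4R)-4-methyl-6-[tri(propan-2-yl)silyl]hex-5-yn-2-one
Conditions: [Rh(OAc)(C2H4)2]2 (2.5 mol%), (S)-DTBM-SEGPHOS (6 mol%), 1,4-dioxane, 80 °C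
Reagents that add atoms: none
Why: Hayashi–Nishimura rhodium-catalysed asymmetric conjugate alkynylation of an enone, in which the bulky silyl group suppresses alkyne dimerisation and the chiral bisphosphine sets C11 as R.

Step 3
Reactants: 6 (4R)-4-methyl-6-[tri(propan-2-yl)silyl]hex-5-yn-2-one; 7 3-[tert-butyl(dimethyl)silyl]oxypropanal
Product: 8 (3R,7R)-9-[tert-butyl(dimethyl)silyl]oxy-7-hydroxy-3-methyl-1-[tri(propan-2-yl)silyl]non-1-yn-5-one
Conditions: (+)-Ipc2BCl, Et3N, Et2O, 0 °C; then 7, −78 → −20 °C; H2O2, pH 7 buffer, MeOH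
Reagents that add atoms: none
Why: Paterson boron aldol of the methyl-side enol diisopinocampheylborinate, where the chiral boron ligands choose the aldehyde face and set the C7 carbinol (moderate reagent control, minor diastereomer removed by chromatography).

Step 4
Reactants: 8 (3R,7R)-9-[tert-butyl(dimethyl)silyl]oxy-7-hydroxy-3-methyl-1-[tri(propan-2-yl)silyl]non-1-yn-5-one
Product: 9 (3R,5R,7R)-1-[tert-butyl(dimethyl)silyl]oxy-7-methyl-9-[tri(propan-2-yl)silyl]non-8-yne-3,5-diol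
Conditions: Me4NBH(OAc)3, MeCN/AcOH (1:1), −30 °C
Reagents that add atoms: none
Why: Evans–Saksena reduction, in which the C7 alkoxy-bound acetoxyborohydride delivers hydride intramolecularly to give the 1,3-anti diol and so sets C9.

Step 5
Reactants: 9 (3R,5R,7R)-1-[tert-butyl(dimethyl)silyl]oxy-7-methyl-9-[tri(propan-2-yl)silyl]non-8-yne-3,5-diol
Product: 10 (3R,5R,7R)-7-methylnon-8-yne-1,3,5-triol
Conditions: Bu4NF, THF, 0 °C → rt
Reagents that add atoms: none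
Why: Fluoride cleaves the primary silyl ether and the alkynyl C–Si bond in one operation (desilylation).

Step 6
Reactants: 10 (3R,5R,7R)-7-methylnon-8-yne-1,3,5-triol
Product: 11 (4S,6R)-6-[(2R)-2-methylbut-3-yn-1-yl]oxane-2,4-diol
Conditions: TEMPO (0.2 equiv), PhI(OAc)2 (1.1 equiv), CH2Cl2, rt
Reagents that add atoms: none
Why: Oxoammonium (TEMPO) oxidation is selective for the primary alcohol, and the aldehyde is captured at once by the C9 hydroxyl as the six-membered lactol, which limits over-oxidation.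

Step 7
Reactants: 11 (4S,6R)-6-[(2R)-2-methylbut-3-yn-1-yl]oxane-2,4-diol; 3 tert-butyl 3-oxo-4-(triphenyl-λ5-phosphanylidene)butanoate
Product: 13 tert-butyl 4-[(2R,4S,6R)-4-hydroxy-6-[(2R)-2-methylbut-3-yn-1-yl]oxan-2-yl]-3-oxobutanoate, via enone 12 (not isolated)
Conditions: 3 (2.5 equiv), NaH (2.5 equiv), THF, 0 °C; then 11, 0 °C → rt; NH4Cl (aq)
Reagents that add atoms: none
Why: Tandem Wittig olefination/oxa-Michael addition: the ylide anion olefinates the open form of the lactol to the E-enone, and the C9 alkoxide adds reversibly to C5 (6-exo) to give the all-equatorial 2,6-cis tetrahydropyran, which sets C5.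

Step 8
Reactants: 13 tert-butyl 4-[(2R,4S,6R)-4-hydroxy-6-[(2R)-2-methylbut-3-yn-1-yl]oxan-2-yl]-3-oxobutanoate
Product: 14 tert-butyl 4-[(2R,4S,6R)-4-[tert-butyl(diphenyl)silyl]oxy-6-[(2R)-2-methylbut-3-yn-1-yl]oxan-2-yl]-3-oxobutanoate
Conditions: t-BuPh2SiCl, imidazole, DMF, rt
Reagents that add atoms: tert-butyl(chloro)diphenylsilane, CC(C)(C)[Si](Cl)(c1ccccc1)c1ccccc1
Why: Silylation of the equatorial C7 hydroxyl with an acid-stable silyl group that survives the later acetal hydrolysis.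

Step 9
Reactants: 15 (3R)-3,7-dimethyloct-6-enal ((R)-citronellal)
Product: 18 (2S)-2-[(2R)-6-methylhept-5-en-2-yl]oxirane, via chloroaldehyde 16 (not isolated), via chlorohydrin 17 (not isolated)
Conditions: (2S,5S)-2,5-diphenylpyrrolidine (10 mol%), NCS, CH2Cl2, 0 °C → rt; NaBH4, MeOH, 0 °C; KOH (aq), EtOH, rt
Reagents that add atoms: none
Why: Jørgensen one-pot enamine α-chlorination, reduction and Williamson closure, where the catalyst sets the C17 chloride and epoxide closure inverts it to the (S)-epoxide.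

Step 10
Reactants: 18 (2S)-2-[(2R)-6-methylhept-5-en-2-yl]oxirane; 19 ethynyl(trimethyl)silane
Product: 20 (4R,5R)-5,9-dimethyl-1-(trimethylsilyl)dec-8-en-1-yn-4-ol
Conditions: 19, n-BuLi, THF, −78 °C; BF3·OEt2; then 18, −78 °C
Reagents that add atoms: none
Why: Yamaguchi–Hirao BF3-promoted opening of the terminal epoxide by the lithium acetylide at the CH2 carbon, which leaves the C17 stereocentre untouched.

Step 11
Reactants: 20 (4R,5R)-5,9-dimethyl-1-(trimethylsilyl)dec-8-en-1-yn-4-ol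
Product: 21 {[(4R,5R)-5,9-dimethyl-1-(trimethylsilyl)dec-8-en-1-yn-4-yl]oxy}(triethyl)silane
Conditions: Et3SiCl, imidazole, CH2Cl2, rt
Reagents that add atoms: chlorotriethylsilane, CC[Si](Cl)(CC)CC
Why: Silyl protection of the C17 hydroxyl so that the aldehyde made next cannot close to a lactol.

Step 12
Reactants: 21 {[(4R,5R)-5,9-dimethyl-1-(trimethylsilyl)dec-8-en-1-yn-4-yl]oxy}(triethyl)silane
Product: 22 (4R,5R)-4-methyl-5-(triethylsilyloxy)-8-(trimethylsilyl)oct-7-ynal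
Conditions: O3, CH2Cl2, −78 °C (Sudan red end point); PPh3, −78 °C → rt
Reagents that add atoms: ozone, [O-][O+]=O
Why: Ozonolysis cleaves the electron-rich trisubstituted alkene much faster than the silylalkyne and gives the C21 aldehyde.

Step 13
Reactants: 22 (4R,5R)-4-methyl-5-(triethylsilyloxy)-8-(trimethylsilyl)oct-7-ynal
Product: 23 (2S,4R,5R)-2-chloro-4-methyl-5-(triethylsilyloxy)-8-(trimethylsilyl)oct-7-ynal
Conditions: (2R,5R)-2,5-diphenylpyrrolidine (10 mol%), NCS, CH2Cl2, 0 °C → rt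
Reagents that add atoms: N-chlorosuccinimide, O=C1CCC(=O)N1Cl
Why: Enamine-catalysed α-chlorination, where the C2-symmetric amine shields one enamine face and sets the C20 chloride as S.

Step 14
Reactants: 23 (2S,4R,5R)-2-chloro-4-methyl-5-(triethylsilyloxy)-8-(trimethylsilyl)oct-7-ynal; 24 1,1-dimethoxypropan-2-one
Product: 25 (4R,5S,7R,8R)-5-chloro-4-hydroxy-1,1-dimethoxy-7-methyl-8-(triethylsilyloxy)-11-(trimethylsilyl)undec-10-yn-2-one
Conditions: 24, LiN(iPr)2, THF, −78 °C; then 23, −78 °C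
Reagents that add atoms: none
Why: Britton-type aldol of the methyl-side lithium enolate with the α-chloroaldehyde, where Cornforth (polar Felkin–Anh) control gives the 1,2-anti chlorohydrin and sets C21.

Step 15
Reactants: 25 (4R,5S,7R,8R)-5-chloro-4-hydroxy-1,1-dimethoxy-7-methyl-8-(triethylsilyloxy)-11-(trimethylsilyl)undec-10-yn-2-one
Product: 27 (4R)-4-hydroxy-1,1-dimethoxy-4-{(2R,4R,5R)-4-methyl-5-[3-(trimethylsilyl)prop-2-yn-1-yl]oxolan-2-yl}butan-2-one, via chlorodiol 26 (not isolated)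
Conditions: PPTS, MeOH, rt; evaporate; AgOSO2CF3, Ag2O, THF, rt → 40 °C
Reagents that add atoms: none
Why: After methanolysis of the triethylsilyl ether, silver-assisted 5-exo-tet displacement of chloride by the C17 hydroxyl (Britton chlorohydrin cycloetherification) inverts C20 and gives the all-cis tetrahydrofuran with the threo C21 carbinol; C23 is kept as a ketone so that no second hydroxyl can reach C20.

Step 16
Reactants: 27 (4R)-4-hydroxy-1,1-dimethoxy-4-{(2R,4R,5R)-4-methyl-5-[3-(trimethylsilyl)prop-2-yn-1-yl]oxolan-2-yl}butan-2-one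
Product: 28 (4R)-4-[tert-butyl(diphenyl)silyl]oxy-1,1-dimethoxy-4-{(2R,4R,5R)-4-methyl-5-[3-(trimethylsilyl)prop-2-yn-1-yl]oxolan-2-yl}butan-2-one
Conditions: t-BuPh2SiCl, imidazole, DMAP (cat.), DMF, rt → 40 °C
Reagents that add atoms: tert-butyl(chloro)diphenylsilane, CC(C)(C)[Si](Cl)(c1ccccc1)c1ccccc1
Why: Silylation of the C21 hydroxyl under conditions that do not activate the dimethyl acetal.

Step 17
Reactants: 28 (4R)-4-[tert-butyl(diphenyl)silyl]oxy-1,1-dimethoxy-4-{(2R,4R,5R)-4-methyl-5-[3-(trimethylsilyl)prop-2-yn-1-yl]oxolan-2-yl}butan-2-one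
Product: 29 (2R,4R)-4-[tert-butyl(diphenyl)silyl]oxy-1,1-dimethoxy-4-{(2R,4R,5R)-4-methyl-5-[3-(trimethylsilyl)prop-2-yn-1-yl]oxolan-2-yl}butan-2-ol
Conditions: Me-CBS oxazaborolidine (0.2 equiv, the enantiomer that delivers the 23R alcohol), catecholborane, toluene, −78 °C
Reagents that add atoms: none
Why: Corey–Bakshi–Shibata reduction of an α-keto acetal with the branched acetal carbon as the large group, where the chosen catalyst enantiomer sets C23 as R (1,3-anti to C21).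

Step 18
Reactants: 29 (2R,4R)-4-[tert-butyl(diphenyl)silyl]oxy-1,1-dimethoxy-4-{(2R,4R,5R)-4-methyl-5-[3-(trimethylsilyl)prop-2-yn-1-yl]oxolan-2-yl}butan-2-ol
Product: 30 (2R,4R)-4-[(2R,4R,5R)-5-(3-bromoprop-2-yn-1-yl)-4-methyloxolan-2-yl]-4-[tert-butyl(diphenyl)silyl]oxy-1,1-dimethoxybutan-2-ol
Conditions: NBS, AgNO3 (10 mol%), acetone, rt
Reagents that add atoms: N-bromosuccinimide, O=C1CCC(=O)N1Br
Why: Silver-catalysed bromodesilylation converts the trimethylsilylalkyne directly into the 1-bromoalkyne through a silver acetylide.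

Step 19
Reactants: 14 tert-butyl 4-[(2R,4S,6R)-4-[tert-butyl(diphenyl)silyl]oxy-6-[(2R)-2-methylbut-3-yn-1-yl]oxan-2-yl]-3-oxobutanoate; 30 (2R,4R)-4-[(2R,4R,5R)-5-(3-bromoprop-2-yn-1-yl)-4-methyloxolan-2-yl]-4-[tert-butyl(diphenyl)silyl]oxy-1,1-dimethoxybutan-2-ol
Product: 31 tert-butyl (5R,7S,9R,11R,17R,18R,20R,21R,23R)-7,21-bis[tert-butyl(diphenyl)silyloxy]-5,9:17,20-diepoxy-23-hydroxy-24,24-dimethoxy-11,18-dimethyl-3-oxotetracosa-12,14-diynoate
Conditions: Pd(PPh3)2Cl2 (5 mol%), CuI (10 mol%), iPr2NH, THF, rt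
Reagents that add atoms: none
Why: Palladium/copper-catalysed Cadiot–Chodkiewicz-type cross-coupling of a terminal alkyne with a 1-bromoalkyne, run without hydroxylamine so that the β-keto ester is not touched.

Step 20
Reactants: 31 tert-butyl (5R,7S,9R,11R,17R,18R,20R,21R,23R)-7,21-bis[tert-butyl(diphenyl)silyloxy]-5,9:17,20-diepoxy-23-hydroxy-24,24-dimethoxy-11,18-dimethyl-3-oxotetracosa-12,14-diynoate
Product: 32 tert-butyl (5R,7S,9R,11R,12Z,14Z,17R,18R,20R,21R,23R)-7,21-bis[tert-butyl(diphenyl)silyloxy]-5,9:17,20-diepoxy-23-hydroxy-24,24-dimethoxy-11,18-dimethyl-3-oxotetracosa-12,14-dienoate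
Conditions: Zn dust activated with Cu(OAc)2 and AgNO3, MeOH/H2O/THF, 40 °C
Reagents that add atoms: none
Why: Boland reduction, where syn delivery of hydrogen at the activated zinc surface turns the conjugated diyne into the Z,Z-diene without over-reduction.

Step 21
Reactants: 32 tert-butyl (5R,7S,9R,11R,12Z,14Z,17R,18R,20R,21R,23R)-7,21-bis[tert-butyl(diphenyl)silyloxy]-5,9:17,20-diepoxy-23-hydroxy-24,24-dimethoxy-11,18-dimethyl-3-oxotetracosa-12,14-dienoate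
Product: 34 (5R,7S,9R,11R,12Z,14Z,17R,18R,20R,21R,23R)-7,21-bis[tert-butyl(diphenyl)silyloxy]-5,9:17,20-diepoxy-24,24-dimethoxy-11,18-dimethyl-3-oxotetracosa-12,14-dien-23-olide, via acylketene 33 (not isolated)
Conditions: toluene (0.5 mM, syringe-pump addition), 110 °C
Reagents that add atoms: none
Why: Thermal loss of tert-butanol from the β-keto ester gives an acylketene that is trapped by the only free hydroxyl (C23) at high dilution, closing the 24-membered lactone (acylketene macrolactonisation).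

Step 22
Reactants: 34 (5R,7S,9R,11R,12Z,14Z,17R,18R,20R,21R,23R)-7,21-bis[tert-butyl(diphenyl)silyloxy]-5,9:17,20-diepoxy-24,24-dimethoxy-11,18-dimethyl-3-oxotetracosa-12,14-dien-23-olide; 35 butanoic acid
Product: 36 (2RS,5R,7S,9R,11R,12Z,14Z,17R,18R,20R,21R,23R)-2-(butanoyloxy)-7,21-bis[tert-butyl(diphenyl)silyloxy]-5,9:17,20-diepoxy-24,24-dimethoxy-11,18-dimethyl-3-oxotetracosa-12,14-dien-23-olide
Conditions: PhIO, 35, CH2Cl2, rt
Reagents that add atoms: none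
Why: Trivalent-iodine α-acyloxylation of a 1,3-dicarbonyl, in which the enol attacks the bis(butanoyloxy)iodane formed in the flask and butanoate is delivered to C2, the only doubly activated position.

Step 23
Reactants: 36 (2RS,5R,7S,9R,11R,12Z,14Z,17R,18R,20R,21R,23R)-2-(butanoyloxy)-7,21-bis[tert-butyl(diphenyl)silyloxy]-5,9:17,20-diepoxy-24,24-dimethoxy-11,18-dimethyl-3-oxotetracosa-12,14-dien-23-olide
Product: 39 (2R,5R,7S,9R,11R,12Z,14Z,17R,18R,20R,21R,23R,24S)-24-(butanoyloxy)-7,21-bis[tert-butyl(diphenyl)silyloxy]-5,9:17,20-diepoxy-2-hydroxy-11,18-dimethyl-3-oxo-2,24-cyclotetracosa-12,14-dien-23-olide, via aldehyde 37 (not isolated), via aldol adduct 38 (not isolated)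
Conditions: CF3CO2H/H2O (9:1), CH2Cl2, 0 °C; evaporate; Et3N (0.5 equiv), CH2Cl2, −20 °C → rt
Reagents that add atoms: water, O
Why: Proposed new method: acid hydrolysis frees the C24 aldehyde, and the acidic C2–H of the 2-acyloxy-1,3-dicarbonyl is then enolised by the amine so that C2 adds to C24 in a 5-(enolexo)-exo-trig aldol that forms the γ-lactone and the 23-membered carbocycle at once. The aldol is reversible, and only a cis aldolate can pass its butanoyl group from O2 to O24 (1,2-acyl shift through a five-membered orthoester), which removes the retro-aldol path and leaves the O2/O24-cis product. Of the two cis isomers the one with C22 on the face of the small O2 substituent, and not of the C3 acyl arm, is expected, giving 2R,24S. The closest known reactions are intramolecular aldol/Knoevenagel cyclisations of acyloxy 1,3-dicarbonyls to butenolides and O-to-O acyl migration in cis-1,2-diol monoesters.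

Step 24
Reactants: 39 (2R,5R,7S,9R,11R,12Z,14Z,17R,18R,20R,21R,23R,24S)-24-(butanoyloxy)-7,21-bis[tert-butyl(diphenyl)silyloxy]-5,9:17,20-diepoxy-2-hydroxy-11,18-dimethyl-3-oxo-2,24-cyclotetracosa-12,14-dien-23-olide
Product: 40 (2S,3R,5S,7S,9R,11R,12Z,14Z,17R,18R,20R,21R,23R,24S)-24-(butanoyloxy)-7,21-bis[tert-butyl(diphenyl)silyloxy]-5,9:17,20-diepoxy-2,3-dihydroxy-11,18-dimethyl-2,24-cyclotetracosa-12,14-dien-23-olide
Conditions: (S)-Me-CBS oxazaborolidine (1 equiv), catecholborane, toluene/CH2Cl2, −78 → −40 °C; MeOH, pH 7 buffer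
Reagents that add atoms: none
Why: Corey–Bakshi–Shibata reduction with the quaternary C2 as the large group gives 3R, and this reagent control is matched with polar Felkin–Anh attack anti to the C2 oxygen; catecholborane leaves the diene alone.

Step 25
Reactants: 40 (2S,3R,5S,7S,9R,11R,12Z,14Z,17R,18R,20R,21R,23R,24S)-24-(butanoyloxy)-7,21-bis[tert-butyl(diphenyl)silyloxy]-5,9:17,20-diepoxy-2,3-dihydroxy-11,18-dimethyl-2,24-cyclotetracosa-12,14-dien-23-olide; 41 butanoic anhydride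
Product: 42 (2S,3R,5S,7S,9R,11R,12Z,14Z,17R,18R,20R,21R,23R,24S)-3,24-bis(butanoyloxy)-7,21-bis[tert-butyl(diphenyl)silyloxy]-5,9:17,20-diepoxy-2-hydroxy-11,18-dimethyl-2,24-cyclotetracosa-12,14-dien-23-olide
Conditions: 41, DMAP, pyridine, CH2Cl2, 0 °C → rt
Reagents that add atoms: none
Why: DMAP-catalysed acylation esterifies the secondary C3 hydroxyl while the tertiary C2 hydroxyl stays free, and any butanoyl exchange between O24 and O3 leads to the same diester.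

Step 26
Reactants: 42 (2S,3R,5S,7S,9R,11R,12Z,14Z,17R,18R,20R,21R,23R,24S)-3,24-bis(butanoyloxy)-7,21-bis[tert-butyl(diphenyl)silyloxy]-5,9:17,20-diepoxy-2-hydroxy-11,18-dimethyl-2,24-cyclotetracosa-12,14-dien-23-olide
Product: 43 (2S,3R,5R,7S,9R,11R,12Z,14Z,17R,18R,20R,21R,23R,24S)-3,24-bis(butanoyloxy)-5,9:17,20-diepoxy-2,7,21-trihydroxy-11,18-dimethyl-2,24-cyclotetracosa-12,14-dien-23-olide (CNP0255197.1)
Conditions: HF·pyridine, pyridine, THF, rt
Reagents that add atoms: none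
Why: Buffered fluoride desilylation removes both silyl ethers (C7, C21) without cleaving the butanoates or the lactone.

**Compound list**

1 | tert-butyl 4-chloro-3-oxobutanoate | CC(C)(C)OC(=O)CC(=O)CCl | starting material
2 | (4-tert-butoxy-2,4-dioxobutyl)(triphenyl)phosphonium chloride | CC(C)(C)OC(=O)CC(=O)C[P+](c1ccccc1)(c1ccccc1)c1ccccc1.[Cl-] | intermediate
3 | tert-butyl 3-oxo-4-(triphenyl-λ5-phosphanylidene)butanoate | CC(C)(C)OC(=O)CC(=O)C=P(c1ccccc1)(c1ccccc1)c1ccccc1 | intermediate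
4 | (3E)-pent-3-en-2-one | C/C=C/C(C)=O | starting material
5 | ethynyltri(propan-2-yl)silane | C#C[Si](C(C)C)(C(C)C)C(C)C | starting material
6 | (4R)-4-methyl-6-[tri(propan-2-yl)silyl]hex-5-yn-2-one | CC(=O)C[C@@H](C)C#C[Si](C(C)C)(C(C)C)C(C)C | intermediate
7 | 3-[tert-butyl(dimethyl)silyl]oxypropanal | CC(C)(C)[Si](C)(C)OCCC=O | starting material
8 | (3R,7R)-9-[tert-butyl(dimethyl)silyl]oxy-7-hydroxy-3-methyl-1-[tri(propan-2-yl)silyl]non-1-yn-5-one | CC(C)(C)[Si](C)(C)OCC[C@@H](O)CC(=O)C[C@@H](C)C#C[Si](C(C)C)(C(C)C)C(C)C | intermediate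
9 | (3R,5R,7R)-1-[tert-butyl(dimethyl)silyl]oxy-7-methyl-9-[tri(propan-2-yl)silyl]non-8-yne-3,5-diol | CC(C)(C)[Si](C)(C)OCC[C@@H](O)C[C@H](O)C[C@@H](C)C#C[Si](C(C)C)(C(C)C)C(C)C | intermediate
10 | (3R,5R,7R)-7-methylnon-8-yne-1,3,5-triol | OCC[C@@H](O)C[C@H](O)C[C@@H](C)C#C | intermediate
11 | (4S,6R)-6-[(2R)-2-methylbut-3-yn-1-yl]oxane-2,4-diol (anomer mixture) | OC1C[C@@H](O)C[C@@H](C[C@@H](C)C#C)O1 | intermediate
12 | tert-butyl (4E,7R,9R,11R)-7,9-dihydroxy-11-methyl-3-oxotridec-4-en-12-ynoate | CC(C)(C)OC(=O)CC(=O)/C=C/C[C@@H](O)C[C@H](O)C[C@@H](C)C#C | intermediate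
13 | tert-butyl 4-[(2R,4S,6R)-4-hydroxy-6-[(2R)-2-methylbut-3-yn-1-yl]oxan-2-yl]-3-oxobutanoate | CC(C)(C)OC(=O)CC(=O)C[C@H]2C[C@@H](O)C[C@@H](C[C@@H](C)C#C)O2 | intermediate
14 | tert-butyl 4-[(2R,4S,6R)-4-[tert-butyl(diphenyl)silyl]oxy-6-[(2R)-2-methylbut-3-yn-1-yl]oxan-2-yl]-3-oxobutanoate | CC(C)(C)OC(=O)CC(=O)C[C@H]2C[C@@H](O[Si](c3ccccc3)(c3ccccc3)C(C)(C)C)C[C@@H](C[C@@H](C)C#C)O2 | intermediate
15 | (3R)-3,7-dimethyloct-6-enal ((R)-citronellal) | CC(C)=CCC[C@@H](C)CC=O | starting material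
16 | (2R,3R)-2-chloro-3,7-dimethyloct-6-enal | O=C[C@H](Cl)[C@H](C)CCC=C(C)C | intermediate
17 | (2R,3R)-2-chloro-3,7-dimethyloct-6-en-1-ol | OC[C@H](Cl)[C@H](C)CCC=C(C)C | intermediate
18 | (2S)-2-[(2R)-6-methylhept-5-en-2-yl]oxirane | C1O[C@H]1[C@H](C)CCC=C(C)C | intermediate
19 | ethynyl(trimethyl)silane | C#C[Si](C)(C)C | starting material
20 | (4R,5R)-5,9-dimethyl-1-(trimethylsilyl)dec-8-en-1-yn-4-ol | C[Si](C)(C)C#CC[C@@H](O)[C@H](C)CCC=C(C)C | intermediate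
21 | {[(4R,5R)-5,9-dimethyl-1-(trimethylsilyl)dec-8-en-1-yn-4-yl]oxy}(triethyl)silane | C[Si](C)(C)C#CC[C@@H](O[Si](CC)(CC)CC)[C@H](C)CCC=C(C)C | intermediate
22 | (4R,5R)-4-methyl-5-(triethylsilyloxy)-8-(trimethylsilyl)oct-7-ynal | C[Si](C)(C)C#CC[C@@H](O[Si](CC)(CC)CC)[C@H](C)CCC=O | intermediate
23 | (2S,4R,5R)-2-chloro-4-methyl-5-(triethylsilyloxy)-8-(trimethylsilyl)oct-7-ynal | C[Si](C)(C)C#CC[C@@H](O[Si](CC)(CC)CC)[C@H](C)C[C@H](Cl)C=O | intermediate
24 | 1,1-dimethoxypropan-2-one | CC(=O)C(OC)OC | starting material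
25 | (4R,5S,7R,8R)-5-chloro-4-hydroxy-1,1-dimethoxy-7-methyl-8-(triethylsilyloxy)-11-(trimethylsilyl)undec-10-yn-2-one | C[Si](C)(C)C#CC[C@@H](O[Si](CC)(CC)CC)[C@H](C)C[C@H](Cl)[C@H](O)CC(=O)C(OC)OC | intermediate
26 | (4R,5S,7R,8R)-5-chloro-4,8-dihydroxy-1,1-dimethoxy-7-methyl-11-(trimethylsilyl)undec-10-yn-2-one | C[Si](C)(C)C#CC[C@@H](O)[C@H](C)C[C@H](Cl)[C@H](O)CC(=O)C(OC)OC | intermediate
27 | (4R)-4-hydroxy-1,1-dimethoxy-4-{(2R,4R,5R)-4-methyl-5-[3-(trimethylsilyl)prop-2-yn-1-yl]oxolan-2-yl}butan-2-one | C[Si](C)(C)C#CC[C@H]3O[C@H](C[C@H]3C)[C@H](O)CC(=O)C(OC)OC | intermediate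
28 | (4R)-4-[tert-butyl(diphenyl)silyl]oxy-1,1-dimethoxy-4-{(2R,4R,5R)-4-methyl-5-[3-(trimethylsilyl)prop-2-yn-1-yl]oxolan-2-yl}butan-2-one | C[Si](C)(C)C#CC[C@H]3O[C@H](C[C@H]3C)[C@H](O[Si](c1ccccc1)(c1ccccc1)C(C)(C)C)CC(=O)C(OC)OC | intermediate
29 | (2R,4R)-4-[tert-butyl(diphenyl)silyl]oxy-1,1-dimethoxy-4-{(2R,4R,5R)-4-methyl-5-[3-(trimethylsilyl)prop-2-yn-1-yl]oxolan-2-yl}butan-2-ol | C[Si](C)(C)C#CC[C@H]3O[C@H](C[C@H]3C)[C@H](O[Si](c1ccccc1)(c1ccccc1)C(C)(C)C)C[C@@H](O)C(OC)OC | intermediate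
30 | (2R,4R)-4-[(2R,4R,5R)-5-(3-bromoprop-2-yn-1-yl)-4-methyloxolan-2-yl]-4-[tert-butyl(diphenyl)silyl]oxy-1,1-dimethoxybutan-2-ol | BrC#CC[C@H]3O[C@H](C[C@H]3C)[C@H](O[Si](c1ccccc1)(c1ccccc1)C(C)(C)C)C[C@@H](O)C(OC)OC | intermediate
31 | tert-butyl (5R,7S,9R,11R,17R,18R,20R,21R,23R)-7,21-bis[tert-butyl(diphenyl)silyloxy]-5,9:17,20-diepoxy-23-hydroxy-24,24-dimethoxy-11,18-dimethyl-3-oxotetracosa-12,14-diynoate | CC(C)(C)OC(=O)CC(=O)C[C@H]2C[C@@H](O[Si](c3ccccc3)(c3ccccc3)C(C)(C)C)C[C@@H](C[C@@H](C)C#CC#CC[C@H]3O[C@H](C[C@H]3C)[C@H](O[Si](c4ccccc4)(c4ccccc4)C(C)(C)C)C[C@@H](O)C(OC)OC)O2 | intermediate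
32 | tert-butyl (5R,7S,9R,11R,12Z,14Z,17R,18R,20R,21R,23R)-7,21-bis[tert-butyl(diphenyl)silyloxy]-5,9:17,20-diepoxy-23-hydroxy-24,24-dimethoxy-11,18-dimethyl-3-oxotetracosa-12,14-dienoate | CC(C)(C)OC(=O)CC(=O)C[C@H]2C[C@@H](O[Si](c3ccccc3)(c3ccccc3)C(C)(C)C)C[C@@H](C[C@@H](C)/C=C\C=C/C[C@H]3O[C@H](C[C@H]3C)[C@H](O[Si](c4ccccc4)(c4ccccc4)C(C)(C)C)C[C@@H](O)C(OC)OC)O2 | intermediate
33 | (5R,7S,9R,11R,12Z,14Z,17R,18R,20R,21R,23R)-7,21-bis[tert-butyl(diphenyl)silyloxy]-5,9:17,20-diepoxy-23-hydroxy-24,24-dimethoxy-11,18-dimethyltetracosa-1,12,14-triene-1,3-dione (acylketene) | O=C=CC(=O)C[C@H]2C[C@@H](O[Si](c3ccccc3)(c3ccccc3)C(C)(C)C)C[C@@H](C[C@@H](C)/C=C\C=C/C[C@H]3O[C@H](C[C@H]3C)[C@H](O[Si](c4ccccc4)(c4ccccc4)C(C)(C)C)C[C@@H](O)C(OC)OC)O2 | intermediate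
34 | (5R,7S,9R,11R,12Z,14Z,17R,18R,20R,21R,23R)-7,21-bis[tert-butyl(diphenyl)silyloxy]-5,9:17,20-diepoxy-24,24-dimethoxy-11,18-dimethyl-3-oxotetracosa-12,14-dien-23-olide (24-membered lactone) | O=C1C[C@H]2C[C@@H](O[Si](c3ccccc3)(c3ccccc3)C(C)(C)C)C[C@@H](C[C@@H](C)/C=C\C=C/C[C@H]3O[C@H](C[C@H]3C)[C@H](O[Si](c4ccccc4)(c4ccccc4)C(C)(C)C)C[C@@H](OC(=O)C1)C(OC)OC)O2 | intermediate
35 | butanoic acid | CCCC(=O)O | starting material
36 | (2RS,5R,7S,9R,11R,12Z,14Z,17R,18R,20R,21R,23R)-2-(butanoyloxy)-7,21-bis[tert-butyl(diphenyl)silyloxy]-5,9:17,20-diepoxy-24,24-dimethoxy-11,18-dimethyl-3-oxotetracosa-12,14-dien-23-olide | O=C1C[C@H]2C[C@@H](O[Si](c3ccccc3)(c3ccccc3)C(C)(C)C)C[C@@H](C[C@@H](C)/C=C\C=C/C[C@H]3O[C@H](C[C@H]3C)[C@H](O[Si](c4ccccc4)(c4ccccc4)C(C)(C)C)C[C@@H](OC(=O)C1OC(=O)CCC)C(OC)OC)O2 | intermediate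
37 | (2RS,5R,7S,9R,11R,12Z,14Z,17R,18R,20R,21R,23R)-2-(butanoyloxy)-7,21-bis[tert-butyl(diphenyl)silyloxy]-5,9:17,20-diepoxy-11,18-dimethyl-3,24-dioxotetracosa-12,14-dien-23-olide | O=C1C[C@H]2C[C@@H](O[Si](c3ccccc3)(c3ccccc3)C(C)(C)C)C[C@@H](C[C@@H](C)/C=C\C=C/C[C@H]3O[C@H](C[C@H]3C)[C@H](O[Si](c4ccccc4)(c4ccccc4)C(C)(C)C)C[C@@H](OC(=O)C1OC(=O)CCC)C=O)O2 | intermediate
38 | (2R,5R,7S,9R,11R,12Z,14Z,17R,18R,20R,21R,23R,24S)-2-(butanoyloxy)-7,21-bis[tert-butyl(diphenyl)silyloxy]-5,9:17,20-diepoxy-24-hydroxy-11,18-dimethyl-3-oxo-2,24-cyclotetracosa-12,14-dien-23-olide | O=C1C[C@H]2C[C@@H](O[Si](c3ccccc3)(c3ccccc3)C(C)(C)C)C[C@@H](C[C@@H](C)/C=C\C=C/C[C@H]3O[C@H](C[C@H]3C)[C@H](O[Si](c4ccccc4)(c4ccccc4)C(C)(C)C)C[C@H]3OC(=O)[C@@]1(OC(=O)CCC)[C@H]3O)O2 | intermediate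
39 | (2R,5R,7S,9R,11R,12Z,14Z,17R,18R,20R,21R,23R,24S)-24-(butanoyloxy)-7,21-bis[tert-butyl(diphenyl)silyloxy]-5,9:17,20-diepoxy-2-hydroxy-11,18-dimethyl-3-oxo-2,24-cyclotetracosa-12,14-dien-23-olide | O=C1C[C@H]2C[C@@H](O[Si](c3ccccc3)(c3ccccc3)C(C)(C)C)C[C@@H](C[C@@H](C)/C=C\C=C/C[C@H]3O[C@H](C[C@H]3C)[C@H](O[Si](c4ccccc4)(c4ccccc4)C(C)(C)C)C[C@H]3OC(=O)[C@@]1(O)[C@H]3OC(=O)CCC)O2 | intermediate
40 | (2S,3R,5S,7S,9R,11R,12Z,14Z,17R,18R,20R,21R,23R,24S)-24-(butanoyloxy)-7,21-bis[tert-butyl(diphenyl)silyloxy]-5,9:17,20-diepoxy-2,3-dihydroxy-11,18-dimethyl-2,24-cyclotetracosa-12,14-dien-23-olide | O[C@@H]1C[C@H]2C[C@@H](O[Si](c3ccccc3)(c3ccccc3)C(C)(C)C)C[C@@H](C[C@@H](C)/C=C\C=C/C[C@H]3O[C@H](C[C@H]3C)[C@H](O[Si](c4ccccc4)(c4ccccc4)C(C)(C)C)C[C@H]3OC(=O)[C@@]1(O)[C@H]3OC(=O)CCC)O2 | intermediate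
41 | butanoic anhydride | CCCC(=O)OC(=O)CCC | starting material
42 | (2S,3R,5S,7S,9R,11R,12Z,14Z,17R,18R,20R,21R,23R,24S)-3,24-bis(butanoyloxy)-7,21-bis[tert-butyl(diphenyl)silyloxy]-5,9:17,20-diepoxy-2-hydroxy-11,18-dimethyl-2,24-cyclotetracosa-12,14-dien-23-olide | CCCC(=O)O[C@@H]1C[C@H]2C[C@@H](O[Si](c3ccccc3)(c3ccccc3)C(C)(C)C)C[C@@H](C[C@@H](C)/C=C\C=C/C[C@H]3O[C@H](C[C@H]3C)[C@H](O[Si](c4ccccc4)(c4ccccc4)C(C)(C)C)C[C@H]3OC(=O)[C@@]1(O)[C@H]3OC(=O)CCC)O2 | intermediate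
43 | (2S,3R,5R,7S,9R,11R,12Z,14Z,17R,18R,20R,21R,23R,24S)-3,24-bis(butanoyloxy)-5,9:17,20-diepoxy-2,7,21-trihydroxy-11,18-dimethyl-2,24-cyclotetracosa-12,14-dien-23-olide (CNP0255197.1) | CCCC(=O)O[C@@H]1C[C@H]2C[C@@H](O)C[C@@H](C[C@@H](C)/C=C\C=C/C[C@H]3O[C@H](C[C@H]3C)[C@H](O)C[C@H]3OC(=O)[C@@]1(O)[C@H]3OC(=O)CCC)O2 | target

**Step count and risks**

Total step count: 26 (1 reagent step, 7 for the west fragment, 10 for the east fragment, 8 after fragment union). Longest linear sequence: 18 steps (steps 9–26).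

Steps most likely to fail:

1. Step 23 (aldol ring contraction with acyl shift). The α-acyloxy aldehyde may epimerise at C23 under base, and the cis pair with the wrong face (2S,24R in the ketone series) may form. The fallback generates the same enol without base. It sets out from 34: diazo transfer (4-acetamidobenzenesulfonyl azide, Et3N, MeCN) gives the 2-diazo-3-oxo macrolactone F1. Its acetal is cleaved with CF3CO2H/H2O to the diazo aldehyde F2. Rh2(OAc)4-catalysed O–H insertion of the carbenoid into butanoic acid 35 then forms the enol of 37 in neutral solution, which is trapped by the aldehyde and rearranges as before. The fallback comes back to the route at 39.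

2. Step 21 (acylketene macrolactonisation). Ketene formation from the tert-butyl ester may be slow and oligomers may compete. The fallback closes the ring at the diyne instead. It sets out from 14 and 30: heating the two in toluene at 110 °C with distillation of tert-butanol joins them through the C1–O–C23 ester and gives the open-chain bromoalkyne–alkyne ester F3. Intramolecular Pd(PPh3)2Cl2/CuI coupling at high dilution gives the macrocyclic 1,3-diyne lactone F4. Zn(Cu/Ag) reduction as in step 20 then gives the Z,Z-diene, and the fallback comes back to the route at 34.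

3. Step 15 (tetrahydrofuran closure beside a β-hydroxy ketone). The C23 ketone may take part in the ionisation, or an epoxide may form through the C21 hydroxyl. The fallback closes the ring before C21–C22 is made. It sets out from 23: NaBH4 gives the chloro alcohol F5. PPTS/MeOH and then AgOSO2CF3/Ag2O close the ring with inversion at C20 to the tetrahydrofuranylmethanol F6. Dess–Martin oxidation gives the aldehyde F7. A MgBr2·OEt2-mediated, chelation-controlled Mukaiyama aldol with the trimethylsilyl enol ether F8 (from 24, Me3SiOSO2CF3, Et3N) gives the threo carbinol, and the fallback comes back to the route at 27.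

Further compounds
F1 | step 23 | (5R,7S,9R,11R,12Z,14Z,17R,18R,20R,21R,23R)-2-diazo-7,21-bis[tert-butyl(diphenyl)silyloxy]-5,9:17,20-diepoxy-24,24-dimethoxy-11,18-dimethyl-3-oxotetracosa-12,14-dien-23-olide | O=C1C[C@H]2C[C@@H](O[Si](c3ccccc3)(c3ccccc3)C(C)(C)C)C[C@@H](C[C@@H](C)/C=C\C=C/C[C@H]3O[C@H](C[C@H]3C)[C@H](O[Si](c4ccccc4)(c4ccccc4)C(C)(C)C)C[C@@H](OC(=O)C1=[N+]=[N-])C(OC)OC)O2
F2 | step 23 | (5R,7S,9R,11R,12Z,14Z,17R,18R,20R,21R,23R)-2-diazo-7,21-bis[tert-butyl(diphenyl)silyloxy]-5,9:17,20-diepoxy-11,18-dimethyl-3,24-dioxotetracosa-12,14-dien-23-olide | O=C1C[C@H]2C[C@@H](O[Si](c3ccccc3)(c3ccccc3)C(C)(C)C)C[C@@H](C[C@@H](C)/C=C\C=C/C[C@H]3O[C@H](C[C@H]3C)[C@H](O[Si](c4ccccc4)(c4ccccc4)C(C)(C)C)C[C@@H](OC(=O)C1=[N+]=[N-])C=O)O2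
F3 | step 21 | (2R,4R)-4-[(2R,4R,5R)-5-(3-bromoprop-2-yn-1-yl)-4-methyloxolan-2-yl]-4-[tert-butyl(diphenyl)silyl]oxy-1,1-dimethoxybutan-2-yl 4-[(2R,4S,6R)-4-[tert-butyl(diphenyl)silyl]oxy-6-[(2R)-2-methylbut-3-yn-1-yl]oxan-2-yl]-3-oxobutanoate | BrC#CC[C@H]3O[C@H](C[C@H]3C)[C@H](O[Si](c1ccccc1)(c1ccccc1)C(C)(C)C)C[C@@H](OC(=O)CC(=O)C[C@H]2C[C@@H](O[Si](c4ccccc4)(c4ccccc4)C(C)(C)C)C[C@@H](C[C@@H](C)C#C)O2)C(OC)OC
F4 | step 21 | (5R,7S,9R,11R,17R,18R,20R,21R,23R)-7,21-bis[tert-butyl(diphenyl)silyloxy]-5,9:17,20-diepoxy-24,24-dimethoxy-11,18-dimethyl-3-oxotetracosa-12,14-diyn-23-olide | O=C1C[C@H]2C[C@@H](O[Si](c3ccccc3)(c3ccccc3)C(C)(C)C)C[C@@H](C[C@@H](C)C#CC#CC[C@H]3O[C@H](C[C@H]3C)[C@H](O[Si](c4ccccc4)(c4ccccc4)C(C)(C)C)C[C@@H](OC(=O)C1)C(OC)OC)O2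
F5 | step 15 | (2S,4R,5R)-2-chloro-4-methyl-5-(triethylsilyloxy)-8-(trimethylsilyl)oct-7-yn-1-ol | C[Si](C)(C)C#CC[C@@H](O[Si](CC)(CC)CC)[C@H](C)C[C@H](Cl)CO
F6 | step 15 | {(2R,4R,5R)-4-methyl-5-[3-(trimethylsilyl)prop-2-yn-1-yl]oxolan-2-yl}methanol | C[Si](C)(C)C#CC[C@H]3O[C@H](C[C@H]3C)CO
F7 | step 15 | (2R,4R,5R)-4-methyl-5-[3-(trimethylsilyl)prop-2-yn-1-yl]oxolane-2-carbaldehyde | C[Si](C)(C)C#CC[C@H]3O[C@H](C[C@H]3C)C=O
F8 | step 15 | [(3,3-dimethoxyprop-1-en-2-yl)oxy](trimethyl)silane | C=C(O[Si](C)(C)C)C(OC)OC
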